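**Retrosynthetic overview**
1. Cut the aryl–CH2 bond of the target: 4-bromo-2-methoxyphenol (aryl electrophile) plus the C-1 homoenolate of hexadecane-3,5-dione, in which the β-carbon of the C-3 ketone acts as the nucleophile.
2. That homoenolate is stored as a strained cyclopropanol, 1-(2-oxotridecyl)cyclopropan-1-ol, and is released on palladium by ring opening.
3. The cyclopropanol comes from an aldol-type cut between C-3 and C-4: the kinetic (methyl-side) enolate of tridecan-2-one plus cyclopropanone, released from its ethyl hemiketal, which is made from the commercial silyl ketal.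
4. Rings: no ring is built. The three-membered ring is bought in the silyl ketal, carried through the aldol step and opened in the last step; the arene is bought intact.

Assumption: the target has no stereocentre (it is achiral and is drawn as the diketo form of a keto–enol mixture), so there is no configuration to set.

**Step 1**
Reactants: 1 (1-ethoxycyclopropoxy)trimethylsilane
Product: 2 1-ethoxycyclopropan-1-ol (cyclopropanone ethyl hemiketal)
Conditions: MeOH (acid-free), rt, 12 h; evaporate below 25 °C, use crude
Reagents that add atoms: none
Why: Neutral methanolysis of the O–SiMe3 bond (transsilylation to MeOSiMe3) frees the hemiketal, which does not collapse because angle strain disfavours the sp2 carbon of cyclopropanone; no stereocentre is formed.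

**Step 2**
Reactants: 2 1-ethoxycyclopropan-1-ol; 3 tridecan-2-one
Product: 7 1-(2-oxotridecyl)cyclopropan-1-ol, via lithium tridec-1-en-2-olate 4 (not isolated), via bromomagnesium 1-ethoxycyclopropan-1-olate 5 (not isolated), via cyclopropanone 6 (not isolated)
Conditions: 3 (1.3 equiv), LiN(iPr)2 (commercial solution, 1.35 equiv), THF, −78 °C, 45 min; separately 2 (1.0 equiv), EtMgBr (1.0 equiv), THF, 0 °C, 15 min; cannulate onto the enolate at −78 °C, then → rt, 6 h; aq NH4Cl
Reagents that add atoms: none
Why: Proposed new method: the kinetic methyl-side lithium enolate 4 adds in an aldol addition to cyclopropanone 6, which is released from magnesium hemiketalate 5 by loss of EtOMgBr, and relief of angle strain on going from sp2 to sp3 makes the addition essentially irreversible (no retro-aldol); the closest known reaction type is the addition of Grignard and alkynyllithium reagents to the same magnesium hemiketalate to give 1-substituted cyclopropanols; no stereocentre is formed.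

**Step 3**
Reactants: 7 1-(2-oxotridecyl)cyclopropan-1-ol; 8 4-bromo-2-methoxyphenol
Product: 10 1-(4-hydroxy-3-methoxyphenyl)hexadecane-3,5-dione ([12]-gingerdione), via arylpalladium homoenolate 9 (not isolated)
Conditions: 7 (1.3 equiv), 8 (1.0 equiv), Pd(OAc)2 (5 mol %), XPhos (10 mol %), Cs2CO3 (3 equiv), toluene, 80 °C, Ar, 12 h; pH 4 buffer work-up
Reagents that add atoms: none
Why: Palladium-catalysed ring-opening cross-coupling of a cyclopropanol with an aryl bromide (homoenolate arylation): zerovalent palladium inserts into the C–Br bond, the cyclopropanol binds as its alkoxide, strain-driven β-carbon elimination gives the ketone-chelated C-bound homoenolate 9, and C(sp2)–C(sp3) reductive elimination, favoured over β-hydride elimination by the bulky biarylphosphine, joins the aryl carbon to C-1; no stereocentre arises.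

**Compound list**
1 | (1-ethoxycyclopropoxy)trimethylsilane | CCOC1(CC1)O[Si](C)(C)C | starting material
2 | 1-ethoxycyclopropan-1-ol (cyclopropanone ethyl hemiketal) | CCOC1(O)CC1 | intermediate
3 | tridecan-2-one | CCCCCCCCCCCC(C)=O | starting material
4 | lithium tridec-1-en-2-olate (kinetic enolate of 3) | CCCCCCCCCCCC(=C)O[Li] | intermediate
5 | bromomagnesium 1-ethoxycyclopropan-1-olate | CCOC1(CC1)O[Mg]Br | intermediate
6 | cyclopropanone | O=C1CC1 | intermediate
7 | 1-(2-oxotridecyl)cyclopropan-1-ol | CCCCCCCCCCCC(=O)CC1(O)CC1 | intermediate
8 | 4-bromo-2-methoxyphenol | COc1cc(Br)ccc1O | starting material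
9 | (4-hydroxy-3-methoxyphenyl)(3,5-dioxohexadecyl)palladium XPhos complex, a divalent palladium homoenolate (phosphine-to-palladium bond written as P+–Pd−) | CCCCCCCCCCCC(=O)CC(=O)CC[Pd-]([P+](C1CCCCC1)(C1CCCCC1)c1ccccc1-c1c(C(C)C)cc(C(C)C)cc1C(C)C)c1ccc(O)c(OC)c1 | intermediate
10 | 1-(4-hydroxy-3-methoxyphenyl)hexadecane-3,5-dione ([12]-gingerdione) | CCCCCCCCCCCC(=O)CC(=O)CCc1ccc(O)c(OC)c1 | target

**Totals**
Total step count: 3. Longest linear sequence: 3 (1 → 2 → 7 → 10).

**Steps most likely to fail, with fallbacks**

Most at risk, step 3. The bromide carries a free phenol, whose phenoxide slows oxidative addition and can bind palladium. The product is an acidic β-diketone that can chelate divalent palladium or be arylated at C-4. Intermediate 9 can also undergo β-hydride elimination to the vinyl diketone. The fallback sets out from 8 and comes back at 10; it keeps a homoenolate arylation for the aryl–CH2 bond but moves it to an ester and builds the diketone afterwards. Compound 8 is benzylated (BnBr, K2CO3, DMF, rt) to 1-(benzyloxy)-4-bromo-2-methoxybenzene F1. Silyl ketal 1 (2 equiv) and ZnCl2 (1 equiv) in Et2O give the ester zinc homoenolate bis(3-ethoxy-3-oxopropyl)zinc F2. F2 is coupled with F1 (Pd(OAc)2, SPhos, THF, 50 °C) to ethyl 3-[4-(benzyloxy)-3-methoxyphenyl]propanoate F3. Crossed Claisen condensation of F3 with enolate 4 (2.2 equiv, THF, −78 → 0 °C) gives 1-[4-(benzyloxy)-3-methoxyphenyl]hexadecane-3,5-dione F4. Hydrogenolysis (H2, Pd/C, EtOAc, rt) then gives 10.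

Second, step 2. The enolate addition to cyclopropanone released in the flask is untested. Release of 6 from 5 may need temperatures at which enolate 4 equilibrates to the internal enolate, which would give the branched regioisomer or self-condensation. The fallback sets out from 3 and comes back at 7; it builds the cyclopropanol by a Kulinkovich reaction on a regiochemically defined ester. Compound 3 is carboxylated on the methyl side (NaH, dimethyl carbonate, THF, reflux) to methyl 3-oxotetradecanoate F5. The ketone is protected (ethylene glycol, p-TsOH, toluene, Dean–Stark) as methyl 2-(2-undecyl-1,3-dioxolan-2-yl)acetate F6. Kulinkovich cyclopropanation (EtMgBr, Ti(OiPr)4, THF/Et2O, 0 °C → rt) gives 1-[(2-undecyl-1,3-dioxolan-2-yl)methyl]cyclopropan-1-ol F7. Mild deketalisation (pyridinium p-toluenesulfonate, acetone/H2O, 40 °C) gives 7.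

Third, step 1. The reaction itself is reliable, but 2 is volatile and ring-opens to ethyl propanoate with traces of acid or base, so material can be lost before step 2. The fallback sets out from 1 and comes back at 7; it replaces the hemiketal with a crystalline, storable cyclopropanone surrogate. Compound 1 is treated with PhSO2Na and HCO2H in MeOH at rt to give 1-(benzenesulfonyl)cyclopropan-1-ol F8. F8 is deprotonated with LiN(iPr)2 (1 equiv, THF, −78 °C), which expels benzenesulfinate and releases 6 at low temperature. Trapping with enolate 4 (1.3 equiv, −78 °C) and aq NH4Cl work-up gives 7.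

**Further compounds**
F1 | step 3 | 1-(benzyloxy)-4-bromo-2-methoxybenzene | COc1cc(Br)ccc1OCc1ccccc1
F2 | step 3 | bis(3-ethoxy-3-oxopropyl)zinc | CCOC(=O)CC[Zn]CCC(=O)OCC
F3 | step 3 | ethyl 3-[4-(benzyloxy)-3-methoxyphenyl]propanoate | CCOC(=O)CCc1ccc(OCc2ccccc2)c(OC)c1
F4 | step 3 | 1-[4-(benzyloxy)-3-methoxyphenyl]hexadecane-3,5-dione | CCCCCCCCCCCC(=O)CC(=O)CCc1ccc(OCc2ccccc2)c(OC)c1
F5 | step 2 | methyl 3-oxotetradecanoate | CCCCCCCCCCCC(=O)CC(=O)OC
F6 | step 2 | methyl 2-(2-undecyl-1,3-dioxolan-2-yl)acetate | CCCCCCCCCCCC1(CC(=O)OC)OCCO1
F7 | step 2 | 1-[(2-undecyl-1,3-dioxolan-2-yl)methyl]cyclopropan-1-ol | CCCCCCCCCCCC1(CC2(O)CC2)OCCO1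
F8 | step 1 | 1-(benzenesulfonyl)cyclopropan-1-ol | OC1(CC1)S(=O)(=O)c1ccccc1
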